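Retrosynthesis: the C3–H bond of the flavone is traced back to C3–Cl; then the two ring bonds of C3 (C2–C3 and C3–C4) are cut together, which shrinks ring C to the furan ring of a 2-aryl-3-silyloxybenzofuran; last, the C2–C1' bond to ring B is cut.
Enabling feature: C3 is the only CH of ring C and sits between the aryl-bearing C2 and the carbonyl carbon C4, so a 2-arylbenzofuran-3-one, which already carries ring A, O1, C2 and C4, lacks only this one carbon.
Forward order: ring A and the five-membered oxygen ring are bought as one piece; ring B is joined by palladium-catalysed α-arylation; the enol is silylated; a dichlorocarbene carbon is then inserted, which turns the furan into ring C; hydrogenolysis of C3–Cl ends the route.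
Stereochemistry: the target has no stereocentre; the single one met on the way (C2 of the arylated benzofuranone, racemic) is erased when the enol is silylated.

Key step: step 3

Remark: the arylated benzofuranone of step 1 is written as its keto tautomer; the keto and 3-hydroxybenzofuran forms give the same silyl ether, and the compound is kept under argon because 2-arylbenzofuran-3-ones autoxidise at C2 in base.

Step 1
Reactants: 1 4,6-dimethoxy-1-benzofuran-3(2H)-one (1.2 equiv); 2 1-bromo-2,3,4-trimethoxybenzene
Product: 4 4,6-dimethoxy-2-(2,3,4-trimethoxyphenyl)-1-benzofuran-3(2H)-one (racemic), via sodium benzofuran-3-olate 3 (not isolated)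
Conditions: Pd(OAc)2 (3 mol%), XPhos (2-dicyclohexylphosphino-2',4',6'-triisopropylbiphenyl, 6 mol%), NaOtBu (2.5 equiv), toluene, 80 °C, Ar; then degassed 1 M HCl, 0 °C
Reagents that add atoms: none
Why: Palladium-catalysed α-arylation of a ketone enolate (Buchwald–Hartwig–Miura type): the excess of NaOtBu holds both 1 and the more acidic product entirely as sodium enolates, which should suppress aldol self-condensation, while the ortho-methoxy group of 2 and the bulky biarylphosphine disfavour a second arylation at the fully substituted C2 of enolate 3.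

Step 2
Reactants: 4 4,6-dimethoxy-2-(2,3,4-trimethoxyphenyl)-1-benzofuran-3(2H)-one
Product: 5 {[4,6-dimethoxy-2-(2,3,4-trimethoxyphenyl)-1-benzofuran-3-yl]oxy}trimethylsilane
Conditions: TMSOTf (1.2 equiv), Et3N (1.5 equiv), CH2Cl2, 0 °C, Ar; evaporation, extraction into dry hexane, filtration; used without chromatography
Reagents that add atoms: trimethylsilyl trifluoromethanesulfonate, C[Si](C)(C)OS(=O)(=O)C(F)(F)F
Why: Silyl enol ether formation with a silyl triflate and a tertiary amine: enolisation of 4 is driven by aromatisation to the benzofuran and the hard silicon electrophile should be taken up at oxygen, which also erases the C2 stereocentre.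

Step 3
Reactants: 5 {[4,6-dimethoxy-2-(2,3,4-trimethoxyphenyl)-1-benzofuran-3-yl]oxy}trimethylsilane; 6 sodium trichloroacetate
Product: 9 3-chloro-5,7-dimethoxy-2-(2,3,4-trimethoxyphenyl)-4H-chromen-4-one (3-chloro-2',3',4',5,7-pentamethoxyflavone), via gem-dichlorocyclopropane adduct 7 (not isolated), via 4-silyloxyflavylium chloride 8 (not isolated)
Conditions: 6 (4 equiv, in portions), Cl2C=CCl2–DME (4:1), reflux (about 110 °C), N2; then aq. NaHCO3
Reagents that add atoms: sodium trichloroacetate (compound 6, source of C3 and its chlorine), [Na+].[O-]C(=O)C(Cl)(Cl)Cl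
Why: Proposed new method: thermal decarboxylation of 6 should release dichlorocarbene, which adds in a concerted [2+1] cheletropic step to the benzofuran C2=C3 enol ether bond of 5 (future flavone C2 and C4) to give adduct 7; departure of the endo chloride together with disrotatory two-electron electrocyclic opening of the old C2–C3 bond, assisted by the lone pairs of O1 and of the silyloxy group, leads to the aromatic flavylium chloride 8, and chloride then takes the silyl group from oxygen to unveil the C4 carbonyl of 9. The closest known reaction types are the dihalocarbene ring expansion of cyclic trimethylsilyl enol ethers to 2-chloro-2-enones and the Ciamician–Dennstedt expansion of indoles to 3-haloquinolines, but neither has been shown on a 3-silyloxybenzofuran. Ring C is not closed by a cyclisation: the three-membered ring is closed by the carbene addition, and the six-membered pyranone arises by expansion of the furan when the shared bond of the bicycle breaks, so that the two surviving cyclopropane bonds become C2–C3 and C3–C4. The two stereocentres of 7 are cis by ring fusion and vanish on aromatisation, so no stereocontrol is needed. The selectivity required is attack of the electrophilic carbene at the enol ether and not at the methoxyarenes, which the two oxygen donors on that double bond should secure, and cleavage of the internal and not an external cyclopropane bond, which orbital symmetry and the gain of the pyrylium sextet enforce. A neutral, base-free carbene source is chosen so that the silyl ether is not cleaved to an enolate, which would be dichloromethylated at C2 instead.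

Step 4
Reactants: 9 3-chloro-5,7-dimethoxy-2-(2,3,4-trimethoxyphenyl)-4H-chromen-4-one
Product: 10 5,7-dimethoxy-2-(2,3,4-trimethoxyphenyl)-4H-chromen-4-one (2',3',4',5,7-pentamethoxyflavone)
Conditions: H2 (1 atm), 10% Pd/C, Et3N (1.5 equiv), EtOAc, rt; stopped after uptake of one equivalent
Reagents that add atoms: none
Why: Palladium-catalysed hydrogenolysis of an activated vinylic C–Cl bond: the chlorine α to the enone carbonyl should be cleaved readily once Et3N scavenges HCl, whereas the push–pull C2=C3 bond of a flavone is slow to hydrogenate at one atmosphere, as benzyl ethers of flavones are routinely hydrogenolysed without touching it.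

Compound list
1 | 4,6-dimethoxy-1-benzofuran-3(2H)-one | COc1cc(OC)c2c(c1)OCC2=O | starting material
2 | 1-bromo-2,3,4-trimethoxybenzene | COc1ccc(Br)c(OC)c1OC | starting material
3 | sodium 4,6-dimethoxy-2-(2,3,4-trimethoxyphenyl)-1-benzofuran-3-olate | COc1cc(OC)c2c([O-])c(-c3ccc(OC)c(OC)c3OC)oc2c1.[Na+] | intermediate (not isolated)
4 | 4,6-dimethoxy-2-(2,3,4-trimethoxyphenyl)-1-benzofuran-3(2H)-one, racemic at C2, keto tautomer | COc1cc(OC)c2c(c1)OC(c1ccc(OC)c(OC)c1OC)C2=O | intermediate
5 | {[4,6-dimethoxy-2-(2,3,4-trimethoxyphenyl)-1-benzofuran-3-yl]oxy}trimethylsilane | COc1cc(OC)c2c(O[Si](C)(C)C)c(-c3ccc(OC)c(OC)c3OC)oc2c1 | intermediate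
6 | sodium trichloroacetate | [Na+].[O-]C(=O)C(Cl)(Cl)Cl | starting material
7 | {[1,1-dichloro-4,6-dimethoxy-1a-(2,3,4-trimethoxyphenyl)-1,1a-dihydro-6bH-cyclopropa[b][1]benzofuran-6b-yl]oxy}trimethylsilane, racemic, cis ring fusion, one enantiomer drawn | COc1cc(OC)c2c(c1)O[C@]1(c3ccc(OC)c(OC)c3OC)C(Cl)(Cl)[C@]21O[Si](C)(C)C | intermediate (not isolated)
8 | 3-chloro-5,7-dimethoxy-2-(2,3,4-trimethoxyphenyl)-4-[(trimethylsilyl)oxy]chromenylium chloride | COc1cc(OC)c2c(O[Si](C)(C)C)c(Cl)c(-c3ccc(OC)c(OC)c3OC)[o+]c2c1.[Cl-] | intermediate (not isolated)
9 | 3-chloro-5,7-dimethoxy-2-(2,3,4-trimethoxyphenyl)-4H-chromen-4-one (3-chloro-2',3',4',5,7-pentamethoxyflavone) | COc1cc(OC)c2c(=O)c(Cl)c(-c3ccc(OC)c(OC)c3OC)oc2c1 | intermediate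
10 | 5,7-dimethoxy-2-(2,3,4-trimethoxyphenyl)-4H-chromen-4-one (2',3',4',5,7-pentamethoxyflavone) | COc1cc(OC)c2c(=O)cc(-c3ccc(OC)c(OC)c3OC)oc2c1 | target

Total step count: 4. Longest linear sequence: 4 steps (from 1 and 2 to 10).

Steps most likely to fail

Step 3 (key step). The trimethylsilyl group may be transferred from the enol oxygen to trichloroacetate or trichloromethanide before the carbene arrives, after which the free enolate would be dichloromethylated at C2 and not cyclopropanated. Addition to the crowded, tetrasubstituted double bond may also be too slow, or the flavylium ion may be captured at C2 by trichloromethanide. The fallback uses known chemistry and gives up the carbon insertion; it sets out from 2 and rejoins the route at 10. Bromine–lithium exchange on 2 (n-BuLi, THF, −78 °C) would give (2,3,4-trimethoxyphenyl)lithium F1, which is formylated with DMF and quenched with dilute HCl to give 2,3,4-trimethoxybenzaldehyde F2. Claisen–Schmidt condensation of this aldehyde with bought 1-(2-hydroxy-4,6-dimethoxyphenyl)ethanone (KOH, EtOH, rt) should give (E)-1-(2-hydroxy-4,6-dimethoxyphenyl)-3-(2,3,4-trimethoxyphenyl)prop-2-en-1-one F3. Oxidative cyclisation of the chalcone with catalytic iodine in DMSO at 130 °C closes ring C by oxa-Michael addition and dehydrogenation and delivers 10.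

Step 1. Reductive elimination from the delocalised, stabilised enolate may be slow. The benzofuranone may self-condense under the basic conditions, a second aryl group may be introduced at C2, or the product enolate may be oxidised at C2 by adventitious air during work-up. The fallback replaces enolate arylation by cross-coupling of a metalated benzofuran; it sets out from 1 and rejoins the route at 4. Silylation of 1 (TIPSOTf, Et3N, CH2Cl2, 0 °C) would give [(4,6-dimethoxy-1-benzofuran-3-yl)oxy]tri(propan-2-yl)silane F4; the bulky silyl group is chosen because smaller ones would migrate from oxygen to a neighbouring carbanion. Deprotonation at the furan C2 (n-BuLi, THF, −78 °C) should give {4,6-dimethoxy-3-[(tri(propan-2-yl)silyl)oxy]-1-benzofuran-2-yl}lithium F5, and ZnCl2 converts it into chlorido{4,6-dimethoxy-3-[(tri(propan-2-yl)silyl)oxy]-1-benzofuran-2-yl}zinc F6. Negishi coupling of the zinc reagent with 2 (Pd(OAc)2, SPhos, THF, 60 °C) would give {[4,6-dimethoxy-2-(2,3,4-trimethoxyphenyl)-1-benzofuran-3-yl]oxy}tri(propan-2-yl)silane F7. Cleavage of the silyl ether with tetrabutylammonium fluoride buffered with acetic acid (THF, 0 °C, Ar) then releases 4.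

Step 4. Hydrogenolysis of the C–Cl bond may stall through catalyst poisoning, or saturation of the C2=C3 bond may compete, so that mixtures of flavone and flavanone result. The fallback no longer tries to stop at the flavone; it sets out from 9 and rejoins the route at 10. Exhaustive hydrogenation (H2, 4 atm, 10% Pd/C, Et3N, EtOAc–EtOH, rt) should remove the chlorine and saturate ring C to give racemic 5,7-dimethoxy-2-(2,3,4-trimethoxyphenyl)-2,3-dihydro-4H-chromen-4-one F8. Dehydrogenation of this flavanone with catalytic iodine in DMSO at 120 °C, a standard flavanone-to-flavone oxidation, restores the C2=C3 bond and gives 10.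

Further compounds
F1 | step 3 | (2,3,4-trimethoxyphenyl)lithium | [Li]c1ccc(OC)c(OC)c1OC
F2 | step 3 | 2,3,4-trimethoxybenzaldehyde | COc1ccc(C=O)c(OC)c1OC
F3 | step 3 | (E)-1-(2-hydroxy-4,6-dimethoxyphenyl)-3-(2,3,4-trimethoxyphenyl)prop-2-en-1-one | COc1cc(O)c(C(=O)/C=C/c2ccc(OC)c(OC)c2OC)c(OC)c1
F4 | step 1 | [(4,6-dimethoxy-1-benzofuran-3-yl)oxy]tri(propan-2-yl)silane | COc1cc(OC)c2c(O[Si](C(C)C)(C(C)C)C(C)C)coc2c1
F5 | step 1 | {4,6-dimethoxy-3-[(tri(propan-2-yl)silyl)oxy]-1-benzofuran-2-yl}lithium | COc1cc(OC)c2c(O[Si](C(C)C)(C(C)C)C(C)C)c([Li])oc2c1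
F6 | step 1 | chlorido{4,6-dimethoxy-3-[(tri(propan-2-yl)silyl)oxy]-1-benzofuran-2-yl}zinc | COc1cc(OC)c2c(O[Si](C(C)C)(C(C)C)C(C)C)c([Zn]Cl)oc2c1
F7 | step 1 | {[4,6-dimethoxy-2-(2,3,4-trimethoxyphenyl)-1-benzofuran-3-yl]oxy}tri(propan-2-yl)silane | COc1cc(OC)c2c(O[Si](C(C)C)(C(C)C)C(C)C)c(-c3ccc(OC)c(OC)c3OC)oc2c1
F8 | step 4 | 5,7-dimethoxy-2-(2,3,4-trimethoxyphenyl)-2,3-dihydro-4H-chromen-4-one, racemic | COc1cc(OC)c2c(c1)OC(CC2=O)c1ccc(OC)c(OC)c1OC
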